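The target is an achiral depside. Ring B (B1 bears CO2Me, B2 OH, B3 CH3, B4 the acyloxy group, B5 H, B6 CH3) minus its ester carbon is symmetric 2,5-dimethylresorcinol, which also supplies ring A. The plan rests on cutting the bond from B1 to that carbon: one magnesium-mediated ortho-formylation of the preformed depside makes it. The feature used is that, next to the B2 hydroxyl, only B1 is a C–H carbon (B3 is methylated), while ring A is fully substituted. The precursor is the mono-ester of 2,5-dimethylresorcinol with the ring A acid, whose acidic para hydroxyl is held as a benzyl ether so that B2–OH is the only unchelated phenol; oxidation, methylation and debenzylation follow.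

Key step: step 6

Remarks on the chemistry
- Ring A positions are counted from the carbon that carries the depside carbonyl (position 1): position 2 OH, position 3 CH3, position 4 OH, position 5 Cl, position 6 CH3. The target is methyl 4-[(5-chloro-2,4-dihydroxy-3,6-dimethylbenzoyl)oxy]-2-hydroxy-3,6-dimethylbenzoate and has no stereocentre.
- The ring A hydroxyl at position 4 (para to the depside carbonyl) is carried as a benzyl ether from step 3 to step 9. This prevents self-acylation of the acid in step 5, removes the most acidic phenol before the formylation, and leaves the carboxylic acid as the only reactive site for methylation. The ring A hydroxyl at position 2 stays free because it is hydrogen-bonded to the adjacent carbonyl and ring A has no open position.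
- The ring A carboxyl carbon is introduced by formylation and oxidation. Formylation precedes chlorination so that the chlorination has only one possible site.
- Assumption: paraformaldehyde is written as monomeric formaldehyde.

Step 1
Reactants: 1 2,5-dimethylbenzene-1,3-diol; 2 N,N-dimethylformamide
Product: 4 2,4-dihydroxy-3,6-dimethylbenzaldehyde, via aryl iminium chloride 3 (not isolated)
Conditions: POCl3, DMF, MeCN, 0 °C → rt; then H2O, 50 °C
Reagents that add atoms: N,N-dimethylformamide CN(C)C=O; water O
Why: Vilsmeier–Haack formylation: the chloroiminium ion made from POCl3 and DMF attacks one of the two equivalent ring C–H carbons of 1 (each ortho to one hydroxyl and para to the other), the iminium group of 3 deactivates the ring against a second attack, and water then hydrolyses 3 to the aldehyde.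

Step 2
Reactants: 4 2,4-dihydroxy-3,6-dimethylbenzaldehyde; 5 sulfuryl chloride
Product: 6 5-chloro-2,4-dihydroxy-3,6-dimethylbenzaldehyde
Conditions: SO2Cl2 (1.05 equiv), Et2O, 0 °C → rt
Reagents that add atoms: sulfuryl chloride O=S(=O)(Cl)Cl
Why: Electrophilic aromatic chlorination: carbon 5 is the only ring C–H left in 4 and is activated by the ortho 4-hydroxyl and the para 2-hydroxyl, so one equivalent of SO2Cl2 should give a single monochloride with no site for a second substitution.

Step 3
Reactants: 6 5-chloro-2,4-dihydroxy-3,6-dimethylbenzaldehyde; 7 benzyl bromide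
Product: 8 4-(benzyloxy)-5-chloro-2-hydroxy-3,6-dimethylbenzaldehyde
Conditions: BnBr (1.1 equiv), K2CO3, DMF, 50 °C
Reagents that add atoms: benzyl bromide BrCc1ccccc1
Why: Williamson ether synthesis: the 4-hydroxyl, para to the formyl group and ortho to chlorine, is the more acidic phenol and is not hydrogen-bonded, whereas the 2-hydroxyl is locked in a chelate with the aldehyde, so a slight excess of BnBr with K2CO3 should alkylate the 4-oxygen only.

Step 4
Reactants: 8 4-(benzyloxy)-5-chloro-2-hydroxy-3,6-dimethylbenzaldehyde
Product: 9 4-(benzyloxy)-5-chloro-2-hydroxy-3,6-dimethylbenzoic acid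
Conditions: NaClO2, NaH2PO4, 2-methyl-2-butene, t-BuOH/THF/H2O, rt
Reagents that add atoms: NaClO2 [Na+].[O-]Cl=O
Why: Pinnick oxidation: chlorous acid oxidises the aldehyde to the acid at buffered pH while 2-methyl-2-butene removes the HOCl formed, and neither the benzyl ether nor the fully substituted ring offers a competing site.

Step 5
Reactants: 9 4-(benzyloxy)-5-chloro-2-hydroxy-3,6-dimethylbenzoic acid; 1 2,5-dimethylbenzene-1,3-diol (4 equiv)
Product: 11 3-hydroxy-2,5-dimethylphenyl 4-(benzyloxy)-5-chloro-2-hydroxy-3,6-dimethylbenzoate, via acyl trifluoroacetate 10 (not isolated)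
Conditions: TFAA (1.2 equiv), toluene, 0 °C; then added to 1 in Et2O, rt; aq NaHCO3 work-up
Reagents that add atoms: trifluoroacetic anhydride O=C(OC(=O)C(F)(F)F)C(F)(F)F (its trifluoroacetyl group is held only in intermediate 10)
Why: Mixed-anhydride esterification with TFAA, a standard way to join hindered salicylic acids to phenols: acyl trifluoroacetate 10 of the 2,6-disubstituted acid ionises easily to an acylium ion that O-acylates 1, the fourfold excess of the symmetric diol favours the mono-ester, the benzyl ether rules out self-acylation through the para oxygen of the acid, and bicarbonate work-up cleaves any aryl trifluoroacetate.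

Step 6
Reactants: 11 3-hydroxy-2,5-dimethylphenyl 4-(benzyloxy)-5-chloro-2-hydroxy-3,6-dimethylbenzoate; 12 formaldehyde (used as paraformaldehyde)
Product: 14 4-formyl-3-hydroxy-2,5-dimethylphenyl 4-(benzyloxy)-5-chloro-2-hydroxy-3,6-dimethylbenzoate, via hydroxymethyl phenol 13 (not isolated)
Conditions: MgCl2 (anhydrous, 4 equiv), Et3N (8 equiv), (CH2O)n (10 equiv), THF, reflux; 1 M HCl work-up
Reagents that add atoms: formaldehyde (from paraformaldehyde) C=O
Why: Et3N and MgCl2 convert the ring B hydroxyl (B2) of 11 into its chloromagnesium phenoxide, the divalent magnesium binds monomeric formaldehyde, and the carbonyl carbon is delivered through a six-membered cyclic transition state to the ortho carbon B1, giving after tautomerisation the magnesium salt of salicyl alcohol 13. A second formaldehyde then accepts hydride from the magnesium alkoxide (Oppenauer-type redox), which yields aldehyde 14 and methanol. The closest known reaction is the Casnati–Skattebøl ortho-formylation of phenols, here applied to a phenol bearing a meta acyloxy group; no ring is closed and no stereocentre is formed. The selectivity required is ortho (B1) against para (B5) on ring B, and it is secured by the chelate, which cannot reach B5, together with the methyl group that blocks the other ortho carbon B3. Ring A cannot compete because it has no C–H bond, its ortho phenoxide being merely held in a chelate with the depside carbonyl, and the benzyl ether on the para oxygen of ring A removes the para phenoxide that could otherwise expel ring B by an elimination–addition (ketene) pathway. The depside carbonyl, flanked by the two ortho substituents of ring A, is shielded against attack by the methoxide equivalents formed.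

Step 7
Reactants: 14 4-formyl-3-hydroxy-2,5-dimethylphenyl 4-(benzyloxy)-5-chloro-2-hydroxy-3,6-dimethylbenzoate
Product: 15 4-{[4-(benzyloxy)-5-chloro-2-hydroxy-3,6-dimethylbenzoyl]oxy}-2-hydroxy-3,6-dimethylbenzoic acid
Conditions: NaClO2, NaH2PO4, 2-methyl-2-butene (large excess), t-BuOH/THF/H2O, 0 °C → rt
Reagents that add atoms: NaClO2 [Na+].[O-]Cl=O
Why: Pinnick oxidation: the chelated salicylaldehyde is oxidised by chlorous acid at pH 3 to 4, where the depside ester and the benzyl ether are inert, and the large excess of 2-methyl-2-butene keeps HOCl away from B5, the one ring C–H para to a phenol.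

Step 8
Reactants: 15 4-{[4-(benzyloxy)-5-chloro-2-hydroxy-3,6-dimethylbenzoyl]oxy}-2-hydroxy-3,6-dimethylbenzoic acid; 16 (trimethylsilyl)diazomethane
Product: 17 methyl 4-{[4-(benzyloxy)-5-chloro-2-hydroxy-3,6-dimethylbenzoyl]oxy}-2-hydroxy-3,6-dimethylbenzoate
Conditions: TMSCHN2 (1.1 equiv), toluene/MeOH, 0 °C
Reagents that add atoms: (trimethylsilyl)diazomethane C[Si](C)(C)C=[N+]=[N-]
Why: Esterification with (trimethylsilyl)diazomethane: the carboxylic acid protonates the reagent and is methylated within minutes in the presence of methanol, whereas the two remaining phenols (the ortho hydroxyl of ring A and B2) are both hydrogen-bonded to ortho carbonyl groups and far less acidic, and the acidic para oxygen of ring A is still benzylated.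

Step 9
Reactants: 17 methyl 4-{[4-(benzyloxy)-5-chloro-2-hydroxy-3,6-dimethylbenzoyl]oxy}-2-hydroxy-3,6-dimethylbenzoate
Product: 18 methyl 4-[(5-chloro-2,4-dihydroxy-3,6-dimethylbenzoyl)oxy]-2-hydroxy-3,6-dimethylbenzoate
Conditions: BCl3 (4 equiv), C6HMe5 (5 equiv), CH2Cl2, −78 °C; CHCl3/MeOH quench
Reagents that add atoms: none
Why: Lewis-acid debenzylation with a cation scavenger: BCl3 ionises the aryl benzyl ether at −78 °C and pentamethylbenzene traps the benzyl cation by Friedel–Crafts alkylation, a non-reductive cleavage that should spare the aryl chloride, the methyl ester and the hindered depside ester.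

Compound list
1 | 2,5-dimethylbenzene-1,3-diol | Cc1cc(O)c(C)c(O)c1 | starting material
2 | N,N-dimethylformamide | CN(C)C=O | starting material
3 | (2,4-dihydroxy-3,6-dimethylbenzylidene)dimethylammonium chloride | C[N+](C)=Cc1c(C)cc(O)c(C)c1O.[Cl-] | intermediate
4 | 2,4-dihydroxy-3,6-dimethylbenzaldehyde | O=Cc1c(C)cc(O)c(C)c1O | intermediate
5 | sulfuryl chloride | O=S(=O)(Cl)Cl | starting material
6 | 5-chloro-2,4-dihydroxy-3,6-dimethylbenzaldehyde | O=Cc1c(C)c(Cl)c(O)c(C)c1O | intermediate
7 | benzyl bromide | BrCc1ccccc1 | starting material
8 | 4-(benzyloxy)-5-chloro-2-hydroxy-3,6-dimethylbenzaldehyde | O=Cc1c(C)c(Cl)c(OCc2ccccc2)c(C)c1O | intermediate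
9 | 4-(benzyloxy)-5-chloro-2-hydroxy-3,6-dimethylbenzoic acid | OC(=O)c1c(C)c(Cl)c(OCc2ccccc2)c(C)c1O | intermediate
10 | 4-(benzyloxy)-5-chloro-2-hydroxy-3,6-dimethylbenzoic trifluoroacetic anhydride | O=C(OC(=O)C(F)(F)F)c1c(C)c(Cl)c(OCc2ccccc2)c(C)c1O | intermediate
11 | 3-hydroxy-2,5-dimethylphenyl 4-(benzyloxy)-5-chloro-2-hydroxy-3,6-dimethylbenzoate | Cc1cc(OC(=O)c2c(C)c(Cl)c(OCc3ccccc3)c(C)c2O)c(C)c(O)c1 | intermediate
12 | formaldehyde (used as paraformaldehyde) | C=O | starting material
13 | 3-hydroxy-4-(hydroxymethyl)-2,5-dimethylphenyl 4-(benzyloxy)-5-chloro-2-hydroxy-3,6-dimethylbenzoate | OCc1c(C)cc(OC(=O)c2c(C)c(Cl)c(OCc3ccccc3)c(C)c2O)c(C)c1O | intermediate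
14 | 4-formyl-3-hydroxy-2,5-dimethylphenyl 4-(benzyloxy)-5-chloro-2-hydroxy-3,6-dimethylbenzoate | O=Cc1c(C)cc(OC(=O)c2c(C)c(Cl)c(OCc3ccccc3)c(C)c2O)c(C)c1O | intermediate
15 | 4-{[4-(benzyloxy)-5-chloro-2-hydroxy-3,6-dimethylbenzoyl]oxy}-2-hydroxy-3,6-dimethylbenzoic acid | OC(=O)c1c(C)cc(OC(=O)c2c(C)c(Cl)c(OCc3ccccc3)c(C)c2O)c(C)c1O | intermediate
16 | (trimethylsilyl)diazomethane | C[Si](C)(C)C=[N+]=[N-] | starting material
17 | methyl 4-{[4-(benzyloxy)-5-chloro-2-hydroxy-3,6-dimethylbenzoyl]oxy}-2-hydroxy-3,6-dimethylbenzoate | COC(=O)c1c(C)cc(OC(=O)c2c(C)c(Cl)c(OCc3ccccc3)c(C)c2O)c(C)c1O | intermediate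
18 | methyl 4-[(5-chloro-2,4-dihydroxy-3,6-dimethylbenzoyl)oxy]-2-hydroxy-3,6-dimethylbenzoate | COC(=O)c1c(C)cc(OC(=O)c2c(C)c(Cl)c(O)c(C)c2O)c(C)c1O | target

Total step count: 9
Longest linear sequence: 9 steps (1 → 4 → 6 → 8 → 9 → 11 → 14 → 15 → 17 → 18); ring B enters as compound 1 in step 5.

Steps most likely to fail

Step 6 (key formylation). The depside ester may be cleaved or transferred by the magnesium phenoxides and the methoxide equivalents formed. The reaction may also stall at the hydroxymethyl stage, or that intermediate may condense with a second phenol to a diarylmethane. Fallback: the late one-carbon installation is given up and ring B is brought in with its ester carbon in place. Setting out from acid 9, activation with TFAA as in step 5 (through mixed anhydride 10) and acylation of purchased methyl 2,4-dihydroxy-3,6-dimethylbenzoate F1 should take place at its 4-hydroxyl, the only phenol not chelated to the ester. This depside coupling returns to the route at 17, from which step 9 follows.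

Step 5 (mono-esterification). Double acylation of the symmetric diol and Friedel–Crafts C-acylation of its electron-rich ring by the acylium ion may both erode the mono-ester. Fallback: setting out from 1, monosilylation (TBSCl, imidazole, DMF) gives 3-{[tert-butyl(dimethyl)silyl]oxy}-2,5-dimethylphenol F2, a nucleophile with a single hydroxyl. Steglich coupling of F2 with 9 (DCC, DMAP cat., CH2Cl2), which passes through no free acylium ion, gives 3-{[tert-butyl(dimethyl)silyl]oxy}-2,5-dimethylphenyl 4-(benzyloxy)-5-chloro-2-hydroxy-3,6-dimethylbenzoate F3. Desilylation with Bu4NF buffered by AcOH in THF at 0 °C returns to the route at 11.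

Step 9 (debenzylation). Boron chelation at the two salicylate-type carbonyls may trigger acyl–oxygen cleavage of the depside on warming, or cleavage of the doubly flanked ether may stall. Fallback: reductive instead of Lewis-acidic cleavage. Setting out from 17, hydrogenolysis over Pd/C under H2 (1 atm) in EtOAc at rt, stopped after uptake of one equivalent so that the aryl chloride is kept, leads directly to 18.

Further compounds
F1 | step 6 | methyl 2,4-dihydroxy-3,6-dimethylbenzoate (purchased coupling partner) | COC(=O)c1c(C)cc(O)c(C)c1O
F2 | step 5 | 3-{[tert-butyl(dimethyl)silyl]oxy}-2,5-dimethylphenol | Cc1cc(O)c(C)c(O[Si](C)(C)C(C)(C)C)c1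
F3 | step 5 | 3-{[tert-butyl(dimethyl)silyl]oxy}-2,5-dimethylphenyl 4-(benzyloxy)-5-chloro-2-hydroxy-3,6-dimethylbenzoate | Cc1cc(OC(=O)c2c(C)c(Cl)c(OCc3ccccc3)c(C)c2O)c(C)c(O[Si](C)(C)C(C)(C)C)c1
F0 | step 9 | none | none
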